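Free monomer is the species to follow. Initiator starts chains, free monomer enters them as monomer in chains, and the two earlier runs show how far this goes.

the same everywhere: free monomer 0.20 M
- Thursday's: initiator 4.3 mM; run made earlier
- Monday's: initiator 7.7 mM; run made earlier
- south: initiator 9.4 mM; time 30 min
- west: initiator 6.0 mM; time 30 min

| run | time / min | monomer in chains / % | free monomer / % |
|---|---|---|---|
| Thursday's | 2.00 | 8 | 91 |
| Thursday's | 5.00 | 19 | 77 |
| Thursday's | 10.0 | 32 | 65 |
| Thursday's | 15.0 | 39 | 62 |
| Thursday's | 20.0 | 45 | 59 |
| Monday's | 2.00 | 12 | 86 |
| Monday's | 5.00 | 29 | 74 |
| Monday's | 10.0 | 41 | 60 |
| Monday's | 15.0 | 48 | 51 |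
| Monday's | 20.0 | 48 | 54 |

(scatter of a reading: 2 percentage points)

- the average divides the monomer in chains by the number of chains begun, living and dead together
- the earlier runs do not show the number of chains; that part of a forecast is a guess

1. which of the two ends with the longer chains by the average number of monomer units in a chain (chains begun, living or dead) ("neither" if they lie within 10%) (south / west / neither)
2. average number of monomer units in a chain (chains begun, living or dead) at the end, south
3. average number of monomer units in a chain (chains begun, living or dead) at the end, west

Monday's run stalls: free monomer reads 51% at 15.0 min and 54% at 20.0 min, flat within the scatter. Their mean, 0.105 M, is read as the residual free monomer M_r, the level where the fall stops in that run (the equilibrium monomer concentration).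

The times then form a ladder, read in logarithms. On the lowest rung, the gap G between free monomer and M_r shrinks with a time τ, the elapsed time over the logarithm of G at the start to G now. Thursday's run gives 7.55 min from its 5.00 min reading and 7.49 min from its 10.0 min reading. Monday's run, with more initiator, gives a shorter 6.31 min from its 5.00 min reading.

On the next rung, G falls by one power of ten every 17.2 min. On the top rung, 30 min holds 1.74 such powers. This reckoning takes the same M_r and Thursday's τ for south and west, and puts the gap at 0.00173 M. It puts monomer in chains at 0.0933 M in either flask.

The runs do not show the chain count, so this reckoning guesses 0.5 chains per initiator. That gives 19.8 for south and 31.1 for west, so this reckoning puts west longer by a factor 1.57.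

The forecast gives west, with 15 for south and 20 for west, and says “The chain count is a guess”.

The flask gives west, with 18.9 for south and 25.0 for west.

    free monomer + living end → monomer in chains + living end, rate k1*[living end]*[free monomer] (k = 0.605 M⁻¹ s⁻¹)
    monomer in chains + living end → free monomer + living end, rate k2*[living end] as long as [monomer in chains] is above zero (k = 0.0608 s⁻¹)
    free monomer + initiator → living end + monomer in chains (k = 0.115 M⁻¹ s⁻¹)
    2 initiator → spent initiator (k = 2.29 M⁻¹ s⁻¹)

At 30.0 min, south holds 49.6% monomer in chains over 0.00526 M living end, and west holds 49.0% over 0.00393 M. M_r is carried to a further flask, like west but charged with 0.80 M free monomer. Charge minus M_r reckons 0.695 M monomer in chains, and over its 0.00525 M living end that makes 132. That flask gives 133, with 0.103 M free monomer left.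

The data are simulated on assumed constants, noise included.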